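**Assumption:** lukianol B has no stereocentre or other stereogenic element, so it is achiral and there is no enantiomer to select. The only stereodescriptor in the route is the E geometry of nitroalkene 8, which does not persist.

## Retrosynthetic overview

1. Lukianol B ⇒ its tris(methyl ether) by global O-demethylation in the last step. The iodine is carried from a commercial iodo-aldehyde, so no late regioselective iodination is needed.
2. Ring B (oxazinone) is closed second, by forming the enol-lactone C(=O)–O bond of an N-phenacyl pyrrole-2-carboxylate.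
3. Ring A (pyrrole) is made first, in one pot. The key C3–C4 bond (C8–C7 of the target) joins the benzylic α-carbon of a 4-methoxyphenylpyruvate to the β-carbon of a 3-iodo-4-methoxy-β-nitrostyrene. The nitroalkene is the α-cation (enolonium) equivalent of an arylacetaldehyde, so two carbons that are both normally enolate carbons are united. N–C2 and N–C5 then come from 2-amino-4'-methoxyacetophenone by condensation and Nef-type closure.
4. Building blocks: the pyruvate from a 4-methoxybenzyl Grignard reagent and diethyl oxalate; the nitroalkene from 3-iodo-4-methoxybenzaldehyde and nitromethane.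

## Route

**Step 1**
Reactants: 1 4-methoxybenzylmagnesium chloride (4-MeOC6H4CH2MgCl, commercial 0.25 M solution in THF); 2 diethyl oxalate
Product: 4 ethyl 3-(4-methoxyphenyl)-2-oxopropanoate, via hemiketal alkoxide ROMgCl 3 (not isolated)
Conditions: 1 added to 2 (2 equiv), THF, −78 °C, 1 h; 1 M HCl, −78 °C → rt
Reagents that add atoms: none
Why: Grignard acylation by a dialkyl oxalate stops at the α-keto ester because tetrahedral adduct 3 is stable at −78 °C and collapses only on acidic quench, and inverse addition into excess oxalate suppresses double addition; no stereocentre is formed.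

**Step 2**
Reactants: 5 3-iodo-4-methoxybenzaldehyde; 6 nitromethane
Product: 8 (E)-2-iodo-1-methoxy-4-(2-nitroethenyl)benzene, via nitro alcohol 7 (not isolated)
Conditions: MeNO2 (5 equiv), NH4OAc (0.5 equiv), AcOH, 100 °C, 3 h
Reagents that add atoms: none
Why: Henry (nitroaldol) condensation gives nitro alcohol 7, which dehydrates in hot AcOH to the conjugated, thermodynamically favoured E nitroalkene; the aryl iodide and methyl ether are inert.

**Step 3 (key step)**
Reactants: 4 ethyl 3-(4-methoxyphenyl)-2-oxopropanoate; 8 (E)-2-iodo-1-methoxy-4-(2-nitroethenyl)benzene; 9 2-amino-1-(4-methoxyphenyl)ethanone hydrochloride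
Product: 12 ethyl 4-(3-iodo-4-methoxyphenyl)-3-(4-methoxyphenyl)-1-[2-(4-methoxyphenyl)-2-oxoethyl]-1H-pyrrole-2-carboxylate, via Michael adduct 10 (not isolated), via enamine 11 (not isolated)
Conditions: 4 + 8 (1:1), Et3N (10 mol%), toluene, rt, 4 h; then 9 (1.5 equiv), NaOAc (1.5 equiv), AcOH, 90 °C, 12 h
Reagents that add atoms: none
Why: Proposed new method: the strongly enolised arylpyruvate adds through its benzylic carbon to the nitroalkene, which serves as the α-cation (enolonium) equivalent of (3-iodo-4-methoxyphenyl)acetaldehyde, so the pyrrole C3–C4 bond is made between two carbons that are each α to a carbonyl-level carbon; the α-keto group of 10 then condenses with the amine (freed from 9 by NaOAc) to enamine 11, whose nitrogen attacks the aci-nitro carbon and, after loss of water and HNO (Nef-type), gives the aromatic pyrrole with the iodoaryl group next to C5–H; the closest known reactions are the base-catalysed Michael addition of α-keto esters to nitroalkenes and the Grob–Camenzind / three-component amine–1,3-dicarbonyl–nitroalkene pyrrole synthesis; the two stereocentres of 10 are destroyed on aromatisation.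

**Step 4**
Reactants: 12 ethyl 4-(3-iodo-4-methoxyphenyl)-3-(4-methoxyphenyl)-1-[2-(4-methoxyphenyl)-2-oxoethyl]-1H-pyrrole-2-carboxylate
Product: 15 7-(3-iodo-4-methoxyphenyl)-3,8-bis(4-methoxyphenyl)-1H-pyrrolo[2,1-c][1,4]oxazin-1-one (lukianol B trimethyl ether), via carboxylate salt RCO2Na 13 (not isolated), via mixed anhydride 14 (not isolated)
Conditions: NaOH (3 equiv), EtOH/H2O, 75 °C, N2; evaporate to dryness (toluene azeotrope); Ac2O (excess), 100 °C, 2 h
Reagents that add atoms: sodium hydroxide, [Na+].[OH-] (sodium and one oxygen in 13; that oxygen can end as the lactone carbonyl oxygen of 15); acetic anhydride, CC(=O)OC(C)=O (acetyl group in 14 only)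
Why: Saponification gives 13, Ac2O converts it into mixed anhydride 14, and the ketone enol oxygen (NaOAc formed in situ as base) acylates intramolecularly to the six-membered enol lactone (enol-lactonisation; C-acylation would need a four-membered ring), the established closure for this ring system; no stereocentre.

**Step 5**
Reactants: 15 7-(3-iodo-4-methoxyphenyl)-3,8-bis(4-methoxyphenyl)-1H-pyrrolo[2,1-c][1,4]oxazin-1-one
Product: 17 lukianol B, 7-(4-hydroxy-3-iodophenyl)-3,8-bis(4-hydroxyphenyl)-1H-pyrrolo[2,1-c][1,4]oxazin-1-one, via tris(dibromoboryl) ether 16 (not isolated)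
Conditions: BBr3 (9 equiv), CH2Cl2, −78 °C → rt; H2O
Reagents that add atoms: boron tribromide, BrB(Br)Br (BBr2 groups in 16 only; 17 gains only hydrogen, from water)
Why: Lewis-acid aryl methyl ether cleavage: BBr3 coordinates each anisole oxygen and bromide removes the methyl group to give borate 16, hydrolysed on work-up; the aryl iodide, the pyrrole and the electron-rich (vinylogous-carbamate-type) enol lactone tolerate BBr3 at low temperature.

## Compound list

1 | 4-methoxybenzylmagnesium chloride (4-MeOC6H4CH2MgCl, 0.25 M in THF) | COc1ccc(C[Mg]Cl)cc1 | starting material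
2 | diethyl oxalate | CCOC(=O)C(=O)OCC | starting material
3 | ethyl 2-(chloromagnesiooxy)-2-ethoxy-3-(4-methoxyphenyl)propanoate (hemiketal alkoxide ROMgCl, racemic) | CCOC(=O)C(Cc1ccc(OC)cc1)(OCC)O[Mg]Cl | intermediate (not isolated)
4 | ethyl 3-(4-methoxyphenyl)-2-oxopropanoate (keto/enol mixture) | CCOC(=O)C(=O)Cc1ccc(OC)cc1 | intermediate
5 | 3-iodo-4-methoxybenzaldehyde | COc1ccc(C=O)cc1I | starting material
6 | nitromethane | C[N+](=O)[O-] | starting material
7 | 1-(3-iodo-4-methoxyphenyl)-2-nitroethanol (racemic) | COc1ccc(C(O)C[N+](=O)[O-])cc1I | intermediate (not isolated)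
8 | (E)-2-iodo-1-methoxy-4-(2-nitroethenyl)benzene | COc1ccc(/C=C/[N+](=O)[O-])cc1I | intermediate
9 | 2-amino-1-(4-methoxyphenyl)ethanone hydrochloride | COc1ccc(cc1)C(=O)CN.Cl | starting material
10 | ethyl 4-(3-iodo-4-methoxyphenyl)-3-(4-methoxyphenyl)-5-nitro-2-oxopentanoate (racemic diastereomer mixture) | CCOC(=O)C(=O)C(c1ccc(OC)cc1)C(C[N+](=O)[O-])c1ccc(OC)c(I)c1 | intermediate (not isolated)
11 | ethyl 4-(3-iodo-4-methoxyphenyl)-3-(4-methoxyphenyl)-2-{[2-(4-methoxyphenyl)-2-oxoethyl]amino}-5-nitropent-2-enoate (racemic, alkene geometry not defined) | CCOC(=O)C(NCC(=O)c1ccc(OC)cc1)=C(c1ccc(OC)cc1)C(C[N+](=O)[O-])c1ccc(OC)c(I)c1 | intermediate (not isolated)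
12 | ethyl 4-(3-iodo-4-methoxyphenyl)-3-(4-methoxyphenyl)-1-[2-(4-methoxyphenyl)-2-oxoethyl]-1H-pyrrole-2-carboxylate | CCOC(=O)c1c(-c2ccc(OC)cc2)c(-c2ccc(OC)c(I)c2)cn1CC(=O)c1ccc(OC)cc1 | intermediate
13 | sodium 4-(3-iodo-4-methoxyphenyl)-3-(4-methoxyphenyl)-1-[2-(4-methoxyphenyl)-2-oxoethyl]-1H-pyrrole-2-carboxylate (RCO2Na) | [Na+].[O-]C(=O)c1c(-c2ccc(OC)cc2)c(-c2ccc(OC)c(I)c2)cn1CC(=O)c1ccc(OC)cc1 | intermediate (not isolated)
14 | acetic 4-(3-iodo-4-methoxyphenyl)-3-(4-methoxyphenyl)-1-[2-(4-methoxyphenyl)-2-oxoethyl]-1H-pyrrole-2-carboxylic anhydride | CC(=O)OC(=O)c1c(-c2ccc(OC)cc2)c(-c2ccc(OC)c(I)c2)cn1CC(=O)c1ccc(OC)cc1 | intermediate (not isolated)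
15 | 7-(3-iodo-4-methoxyphenyl)-3,8-bis(4-methoxyphenyl)-1H-pyrrolo[2,1-c][1,4]oxazin-1-one | O=c1oc(-c2ccc(OC)cc2)cn2cc(-c3ccc(OC)c(I)c3)c(-c3ccc(OC)cc3)c12 | intermediate
16 | 7-[4-(dibromoboryloxy)-3-iodophenyl]-3,8-bis[4-(dibromoboryloxy)phenyl]-1H-pyrrolo[2,1-c][1,4]oxazin-1-one | O=c1oc(-c2ccc(OB(Br)Br)cc2)cn2cc(-c3ccc(OB(Br)Br)c(I)c3)c(-c3ccc(OB(Br)Br)cc3)c12 | intermediate (not isolated)
17 | lukianol B, 7-(4-hydroxy-3-iodophenyl)-3,8-bis(4-hydroxyphenyl)-1H-pyrrolo[2,1-c][1,4]oxazin-1-one (achiral) | O=c1oc(-c2ccc(O)cc2)cn2cc(-c3ccc(O)c(I)c3)c(-c3ccc(O)cc3)c12 | target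

## Step count and risks

Total step count: 5 (steps 1 and 2 run in parallel).
Longest linear sequence: 4 steps (1 or 2 → 3 → 4 → 5).

**Most likely to fail, in order:**

**Step 3 (one-pot Michael addition / amine condensation / Nef-type pyrrole closure).** The risks are self-condensation of the free amino ketone to a dihydropyrazine, sluggish closure onto the aci-nitro carbon, and nitrosation of the free pyrrole C5 position by the HNO released. The fallback takes the ring nitrogen from the nitro group instead of from the amino ketone. It sets out from adduct 10, isolated after the Et3N stage. Reduction of the nitro group with Fe powder in AcOH/EtOH at 70 °C is followed by spontaneous condensation of the amine with the α-keto group, giving the cyclic imine ethyl 3-(3-iodo-4-methoxyphenyl)-4-(4-methoxyphenyl)-3,4-dihydro-2H-pyrrole-5-carboxylate F1. Dehydrogenation with DDQ in toluene gives ethyl 4-(3-iodo-4-methoxyphenyl)-3-(4-methoxyphenyl)-1H-pyrrole-2-carboxylate F2. N-alkylation with commercial 2-bromo-1-(4-methoxyphenyl)ethanone (COc1ccc(cc1)C(=O)CBr) and K2CO3 in DMF comes back to the route at 12.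

**Step 5 (BBr3 on the iodinated enol lactone).** The risks are opening of the enol lactone, incomplete cleavage through precipitation of partly demethylated borates, and acid-induced loss of iodine on warming. The fallback reverses the order, deprotecting before the lactone exists and finishing with an ester cleavage instead of an ether cleavage. It sets out from 12. Excess BBr3 in CH2Cl2 (−78 °C → rt, prolonged; any surviving ester is cleaved by aqueous NaOH in the work-up) removes the three methyl ethers and the ethyl ester, giving 4-(4-hydroxy-3-iodophenyl)-3-(4-hydroxyphenyl)-1-[2-(4-hydroxyphenyl)-2-oxoethyl]-1H-pyrrole-2-carboxylic acid F3. Ac2O/NaOAc at 100 °C closes the lactone and acetylates the phenols, giving 7-(4-acetoxy-3-iodophenyl)-3,8-bis(4-acetoxyphenyl)-1H-pyrrolo[2,1-c][1,4]oxazin-1-one F4. Brief methanolysis of the three aryl acetates (catalytic K2CO3, MeOH, 0 °C), which are far more electrophilic than the pyrrole-conjugated lactone, comes back to the route at 17.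

**Step 1 (benzylic Grignard reagent with oxalate).** The risks are Wurtz coupling of the reagent, double addition, and attack through the ring ortho position. The fallback replaces the organometallic acylation by an enolate acylation and decarboxylation. It sets out from 2. Claisen condensation with commercial ethyl (4-methoxyphenyl)acetate (CCOC(=O)Cc1ccc(OC)cc1; NaOEt, EtOH/Et2O) gives diethyl 2-(4-methoxyphenyl)-3-oxobutanedioate F5. Heating in aqueous H2SO4/AcOH hydrolyses both esters and decarboxylates the β-keto acid, giving 3-(4-methoxyphenyl)-2-oxopropanoic acid F6. Fischer esterification (EtOH, catalytic H2SO4) comes back to the route at 4.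

## Further compounds

F1 | step 3 | ethyl 3-(3-iodo-4-methoxyphenyl)-4-(4-methoxyphenyl)-3,4-dihydro-2H-pyrrole-5-carboxylate (racemic diastereomer mixture) | CCOC(=O)C1=NCC(c2ccc(OC)c(I)c2)C1c1ccc(OC)cc1
F2 | step 3 | ethyl 4-(3-iodo-4-methoxyphenyl)-3-(4-methoxyphenyl)-1H-pyrrole-2-carboxylate | CCOC(=O)c1[nH]cc(-c2ccc(OC)c(I)c2)c1-c1ccc(OC)cc1
F3 | step 5 | 4-(4-hydroxy-3-iodophenyl)-3-(4-hydroxyphenyl)-1-[2-(4-hydroxyphenyl)-2-oxoethyl]-1H-pyrrole-2-carboxylic acid | OC(=O)c1c(-c2ccc(O)cc2)c(-c2ccc(O)c(I)c2)cn1CC(=O)c1ccc(O)cc1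
F4 | step 5 | 7-(4-acetoxy-3-iodophenyl)-3,8-bis(4-acetoxyphenyl)-1H-pyrrolo[2,1-c][1,4]oxazin-1-one | O=c1oc(-c2ccc(OC(C)=O)cc2)cn2cc(-c3ccc(OC(C)=O)c(I)c3)c(-c3ccc(OC(C)=O)cc3)c12
F5 | step 1 | diethyl 2-(4-methoxyphenyl)-3-oxobutanedioate (racemic, largely enolised) | CCOC(=O)C(=O)C(C(=O)OCC)c1ccc(OC)cc1
F6 | step 1 | 3-(4-methoxyphenyl)-2-oxopropanoic acid | COc1ccc(CC(=O)C(=O)O)cc1
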